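**Retrosynthetic overview**

1. The target is three fully substituted phloroglucinol rings joined by two CH2 groups: ring A (butanoyl para to OMe), ring B (acetyl) and ring C. The last operations are C-butanoylation at C1 of ring C and hydrogenolysis of five benzyl ethers.
2. The strategy rests on ring C: C1 butanoyl lies between C2–OMe and C6–OH, with C3–Me, C4–OH and the C5 methylene bridge. A methoxy group ortho to the acyl carbon and next to the methyl is not reachable by O-methylation of an acylphloroglucinol, so ring C is built last.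
3. Ring C is cut by a benzannulation into a racemic 4-(ArCH2)-2-methyl-3-silyloxycyclobutenone (C6, C5, C4, C3) and methoxyethyne (C1, C2). This forms C6–C1, C2–C3 and C5–C6 and delivers the three oxygens as OH, OMe and OSi; the silyl ether is cleaved in the same flask.
4. The cyclobutenone comes from a ketene–ynol ether [2+2] cycloaddition of the ring A–ring B propanoyl chloride with 1-(triisopropylsilyloxy)propyne. The ring A–ring B acid comes from an ortho-quinone methide coupling of the aspidinol Mannich base with a phloroacetophenone-derived propanoic acid, then perbenzylation.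
5. Ring order: rings A and B are purchased aromatic rings, the four-membered ring is made in step 10, and ring C is closed in step 12.

Key step: step 12

Notation and assumption: ring C is numbered C1 (butanoyl), C2 (OMe), C3 (Me), C4 (OH), C5 (CH2 to ring B), C6 (OH); Ar = 3-acetyl-2,4,6-tris(benzyloxy)-5-{[2,4-bis(benzyloxy)-3-butanoyl-6-methoxy-5-methylphenyl]methyl}phenyl; the target has no stereocentre, and the one stereocentre carried on the route (C4 of the cyclobutenone) is racemic and is lost on aromatisation.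

**Route**

Step 1
Reactants: 1 2-methylbenzene-1,3,5-triol
Product: 2 1-(2,4,6-trihydroxy-3-methylphenyl)butan-1-one
Conditions: PrCOCl, AlCl3, PhNO2, rt to 60 °C; then ice/aq HCl
Reagents that add atoms: butanoyl chloride, CCCC(=O)Cl
Why: Friedel–Crafts acylation in which the two free ring carbons are equivalent and the first acyl group deactivates the ring towards a second.

Step 2
Reactants: 2 1-(2,4,6-trihydroxy-3-methylphenyl)butan-1-one
Product: 3 aspidinol [1-(2,6-dihydroxy-4-methoxy-3-methylphenyl)butan-1-one]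
Conditions: Me2SO4 (1.0 equiv), K2CO3 (1.0 equiv), acetone, rt
Reagents that add atoms: dimethyl sulfate, COS(=O)(=O)OC
Why: Williamson O-methylation should take place first at the 4-hydroxyl, which is para to the ketone, the most acidic and not tied up in a hydrogen bond to the carbonyl.

Step 3
Reactants: 3 aspidinol
Product: 4 1-{3-[(dimethylamino)methyl]-2,6-dihydroxy-4-methoxy-5-methylphenyl}butan-1-one
Conditions: CH2(NMe2)2 (1.5 equiv), CH2Cl2, rt
Reagents that add atoms: N,N,N',N'-tetramethylmethanediamine, CN(C)CN(C)C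
Why: phenolic Mannich aminomethylation at the only unsubstituted ring carbon, ortho to a free hydroxyl.

Step 4
Reactants: 5 1-(2,4,6-trihydroxyphenyl)ethan-1-one, 6 prop-2-enoic acid
Product: 9 3-(3-acetyl-2,4,6-trihydroxyphenyl)propanoic acid, via 6-acetyl-5,7-dihydroxychroman-2-one 7 (not isolated), via 8-acetyl-5,7-dihydroxychroman-2-one 8 (not isolated)
Conditions: Amberlyst 15, 1,4-dioxane/toluene, 100 °C; filter, evaporate; aq NaOH, THF, rt, N2; 1 M HCl to pH 3, 0 °C
Reagents that add atoms: sodium hydroxide, [Na+].[OH-]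
Why: acid-catalysed conjugate hydroarylation (Friedel–Crafts Michael addition) at one of the two equivalent free carbons is followed by lactonisation, which lowers ring nucleophilicity and should hold the reaction at mono-alkylation, and saponification converges either lactone on one acid.

Step 5
Reactants: 4 1-{3-[(dimethylamino)methyl]-2,6-dihydroxy-4-methoxy-5-methylphenyl}butan-1-one, 9 3-(3-acetyl-2,4,6-trihydroxyphenyl)propanoic acid
Product: 11 3-[3-acetyl-5-[(3-butanoyl-2,4-dihydroxy-6-methoxy-5-methylphenyl)methyl]-2,4,6-trihydroxyphenyl]propanoic acid, via ortho-quinone methide 10 (not isolated)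
Conditions: 1,4-dioxane, 100 °C, N2, the acid in slight excess; then 1 M HCl
Reagents that add atoms: none
Why: thermal loss of dimethylamine from the Mannich base gives an ortho-quinone methide that the single free ring carbon of 9 should attack in a Friedel–Crafts-type conjugate addition, while the ammonium carboxylate formed from 4 and 9 keeps the side chain from lactonising.

Step 6
Reactants: 11 3-[3-acetyl-5-[(3-butanoyl-2,4-dihydroxy-6-methoxy-5-methylphenyl)methyl]-2,4,6-trihydroxyphenyl]propanoic acid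
Product: 12 benzyl 3-Ar-propanoate (ArCH2CH2CO2Bn)
Conditions: BnBr (9 equiv), K2CO3, Bu4NI (cat.), DMF, 60 °C
Reagents that add atoms: benzyl bromide, BrCc1ccccc1
Why: exhaustive Williamson O-benzylation of the five phenols with esterification of the carboxylate, O-alkylation being favoured in DMF on rings that have no free carbon.

Step 7
Reactants: 12 benzyl 3-Ar-propanoate
Product: 13 3-Ar-propanoic acid (ArCH2CH2CO2H)
Conditions: LiOH, THF/MeOH/H2O, rt; then 1 M HCl
Reagents that add atoms: lithium hydroxide, [Li+].[OH-]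
Why: saponification of the unhindered alkyl benzyl ester, to which aryl benzyl ethers and the hindered aryl ketones are inert.

Step 8
Reactants: 13 3-Ar-propanoic acid
Product: 14 3-Ar-propanoyl chloride
Conditions: (COCl)2, DMF (cat.), CH2Cl2, 0 °C to rt; evaporate
Reagents that add atoms: oxalyl chloride, O=C(Cl)C(=O)Cl
Why: acid chloride formation through the catalytic chloroiminium species gives only volatile by-products, so the crude chloride can be used directly.

Step 9
Reactants: 15 prop-1-yne
Product: 18 triisopropyl(prop-1-yn-1-yloxy)silane, via prop-1-ynyllithium 16 (not isolated), via lithium prop-1-yn-1-olate 17 (not isolated)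
Conditions: n-BuLi, THF, −78 °C; LiOOt-Bu (from t-BuOOH, LiN(SiMe3)2), −78 to 0 °C; i-Pr3SiOTf, −78 °C to rt
Reagents that add atoms: tert-butyl hydroperoxide, CC(C)(C)OO; triisopropylsilyl trifluoromethanesulfonate, CC(C)[Si](C(C)C)(C(C)C)OS(=O)(=O)C(F)(F)F
Why: electrophilic oxygenation of the lithium acetylide by lithium tert-butyl peroxide gives the ynolate, which the bulky silyl triflate should silylate on oxygen and not on carbon.

Step 10
Reactants: 14 3-Ar-propanoyl chloride, 18 triisopropyl(prop-1-yn-1-yloxy)silane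
Product: 20 rac-4-(ArCH2)-2-methyl-3-(triisopropylsilyloxy)cyclobut-2-en-1-one, via ketene 19 (not isolated)
Conditions: Et3N (1.5 equiv), CH2Cl2, rt, acid chloride added by syringe pump to a threefold excess of the silyl ynol ether; filter through Et3N-treated silica
Reagents that add atoms: none
Why: dehydrochlorination gives the aldoketene, whose carbonyl carbon should bond to the methyl-bearing β-carbon of the silyl ynol ether in a regiospecific ketene–alkyne [2+2] cycloaddition, with slow addition and excess ynol ether holding back ketene dimerisation and C4 formed as a racemate.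

Step 11
Reactants: 21 2-chloro-1,1-dimethoxyethane
Product: 23 methoxyethyne, via sodium methoxyethynide 22 (not isolated)
Conditions: NaNH2 (3 equiv), liq NH3, −33 °C; sat. aq NaCl, −70 °C; distil into a cold trap
Reagents that add atoms: none
Why: two base-induced eliminations (methanol, then hydrogen chloride) give the alkynyl ether, which is held as its sodium acetylide until the cold aqueous quench.

Step 12
Reactants: 20 rac-4-(ArCH2)-2-methyl-3-(triisopropylsilyloxy)cyclobut-2-en-1-one, 23 methoxyethyne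
Product: 29 2-(ArCH2)-5-methoxy-4-methylbenzene-1,3-diol, via siloxyvinylketene 24 (not isolated), via 4-vinylcyclobutenone adduct 25 (not isolated), via dienylketene 26 (not isolated), via cyclohexa-2,4-dienone 27 (not isolated), via silyl ether phenol 28 (not isolated)
Conditions: toluene, sealed tube, 80 to 110 °C, alkyne in fivefold excess; cool, evaporate; Bu4NF, AcOH, THF, 0 °C
Reagents that add atoms: none
Why: Four-electron electrocyclic opening of 20 (C1–C4 bond of the cyclobutenone, bridging substituent rotating outward) gives siloxyvinylketene 24, whose ketene C=C adds methoxyethyne in a [2+2] cycloaddition (ketene carbonyl carbon to the unsubstituted alkyne carbon = ring C bond C6–C1, ketene α-carbon to the methoxy carbon = C3–C2) to give 4-vinylcyclobutenone 25. Reversible four-electron opening of 25 gives dienylketene 26, and ring C then closes by a six-electron disrotatory electrocyclisation of the ketene carbon onto the diene terminus that carries the bridging methylene (C6–C5), giving cyclohexadienone 27, which tautomerises to silyl ether phenol 28; buffered fluoride then cleaves the aryl silyl ether in the same flask, driven by the Si–F bond, to give diol 29. The closest known reaction type is the Danheiser benzannulation of cyclobutenones with alkoxyalkynes, here with a 3-siloxycyclobutenone as the vinylketene source. No stereocentre is set, because the racemic centres of 20, 25 and 27 all end as aromatic carbons. The step needs regiocontrol only, and this comes from the polarity of the partners (electrophilic ketene carbonyl carbon, nucleophilic β-carbon of the ynol ether), which puts the methoxy carbon next to the methyl carbon and the unsubstituted carbon next to the new hydroxyl. Benzyl ethers and the hindered aryl ketones should be inert to neutral heating and to buffered fluoride, and the excess of alkyne limits acylation of the product phenol by 24.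

Step 13
Reactants: 29 2-(ArCH2)-5-methoxy-4-methylbenzene-1,3-diol
Product: 30 1-[3-(ArCH2)-2,4-dihydroxy-6-methoxy-5-methylphenyl]butan-1-one
Conditions: (PrCO)2O (1.2 equiv), BF3·OEt2, CH2Cl2, 0 °C to rt; then H2O/MeOH
Reagents that add atoms: butanoic anhydride, CCCC(=O)OC(=O)CCC
Why: Friedel–Crafts acylation should occur at C1 of ring C, the only free carbon on the three oxygenated rings, which is activated by the ortho hydroxyl, the ortho methoxy and the para hydroxyl.

Step 14
Reactants: 30 1-[3-(ArCH2)-2,4-dihydroxy-6-methoxy-5-methylphenyl]butan-1-one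
Product: 31 CNP0184345.0 (target)
Conditions: H2 (1 atm), Pd/C, EtOAc/MeOH, rt
Reagents that add atoms: none
Why: hydrogenolysis of the five benzyl aryl ethers, under which the chelated, ring-conjugated ketones should not be reduced.

**Compound list**

1 | 2-methylbenzene-1,3,5-triol | Cc1c(O)cc(O)cc1O | starting material
2 | 1-(2,4,6-trihydroxy-3-methylphenyl)butan-1-one | CCCC(=O)c1c(O)cc(O)c(C)c1O | intermediate
3 | aspidinol, 1-(2,6-dihydroxy-4-methoxy-3-methylphenyl)butan-1-one | CCCC(=O)c1c(O)cc(OC)c(C)c1O | intermediate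
4 | 1-{3-[(dimethylamino)methyl]-2,6-dihydroxy-4-methoxy-5-methylphenyl}butan-1-one | CCCC(=O)c1c(O)c(CN(C)C)c(OC)c(C)c1O | intermediate
5 | 1-(2,4,6-trihydroxyphenyl)ethan-1-one | CC(=O)c1c(O)cc(O)cc1O | starting material
6 | prop-2-enoic acid | C=CC(=O)O | starting material
7 | 6-acetyl-5,7-dihydroxychroman-2-one | O=C1CCc2c(O1)cc(O)c(C(C)=O)c2O | intermediate (not isolated)
8 | 8-acetyl-5,7-dihydroxychroman-2-one | O=C1CCc2c(O1)c(C(C)=O)c(O)cc2O | intermediate (not isolated)
9 | 3-(3-acetyl-2,4,6-trihydroxyphenyl)propanoic acid | CC(=O)c1c(O)cc(O)c(CCC(=O)O)c1O | intermediate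
10 | 2-butanoyl-3-hydroxy-5-methoxy-4-methyl-6-methylidenecyclohexa-2,4-dien-1-one | CCCC(=O)C1=C(O)C(C)=C(OC)C(=C)C1=O | intermediate (not isolated)
11 | 3-[3-acetyl-5-[(3-butanoyl-2,4-dihydroxy-6-methoxy-5-methylphenyl)methyl]-2,4,6-trihydroxyphenyl]propanoic acid | CCCC(=O)c1c(O)c(C)c(OC)c(Cc2c(O)c(CCC(=O)O)c(O)c(C(C)=O)c2O)c1O | intermediate
12 | benzyl 3-Ar-propanoate | O=C(OCc1ccccc1)CCc2c(OCc3ccccc3)c(Cc3c(OCc4ccccc4)c(C(=O)CCC)c(OCc4ccccc4)c(C)c3OC)c(OCc3ccccc3)c(C(C)=O)c2OCc2ccccc2 | intermediate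
13 | 3-Ar-propanoic acid | O=C(O)CCc2c(OCc3ccccc3)c(Cc3c(OCc4ccccc4)c(C(=O)CCC)c(OCc4ccccc4)c(C)c3OC)c(OCc3ccccc3)c(C(C)=O)c2OCc2ccccc2 | intermediate
14 | 3-Ar-propanoyl chloride | O=C(Cl)CCc2c(OCc3ccccc3)c(Cc3c(OCc4ccccc4)c(C(=O)CCC)c(OCc4ccccc4)c(C)c3OC)c(OCc3ccccc3)c(C(C)=O)c2OCc2ccccc2 | intermediate
15 | prop-1-yne | CC#C | starting material
16 | prop-1-ynyllithium | [Li]C#CC | intermediate (not isolated)
17 | lithium prop-1-yn-1-olate | [Li]OC#CC | intermediate (not isolated)
18 | triisopropyl(prop-1-yn-1-yloxy)silane | CC#CO[Si](C(C)C)(C(C)C)C(C)C | intermediate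
19 | 3-Ar-prop-1-en-1-one (ketene ArCH2CH=C=O) | O=C=CCc2c(OCc3ccccc3)c(Cc3c(OCc4ccccc4)c(C(=O)CCC)c(OCc4ccccc4)c(C)c3OC)c(OCc3ccccc3)c(C(C)=O)c2OCc2ccccc2 | intermediate (not isolated)
20 | rac-4-(ArCH2)-2-methyl-3-(triisopropylsilyloxy)cyclobut-2-en-1-one | CC1=C(O[Si](C(C)C)(C(C)C)C(C)C)C(Cc2c(OCc3ccccc3)c(Cc3c(OCc4ccccc4)c(C(=O)CCC)c(OCc4ccccc4)c(C)c3OC)c(OCc3ccccc3)c(C(C)=O)c2OCc2ccccc2)C1=O | intermediate (key-step precursor)
21 | 2-chloro-1,1-dimethoxyethane | COC(CCl)OC | starting material
22 | sodium methoxyethynide | [Na]C#COC | intermediate (not isolated)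
23 | methoxyethyne | COC#C | intermediate
24 | (3Z)-5-Ar-2-methyl-3-(triisopropylsilyloxy)penta-1,3-dien-1-one | O=C=C(C)/C(O[Si](C(C)C)(C(C)C)C(C)C)=C/Cc2c(OCc3ccccc3)c(Cc3c(OCc4ccccc4)c(C(=O)CCC)c(OCc4ccccc4)c(C)c3OC)c(OCc3ccccc3)c(C(C)=O)c2OCc2ccccc2 | intermediate (not isolated)
25 | rac-3-methoxy-4-methyl-4-[(1Z)-3-Ar-1-(triisopropylsilyloxy)prop-1-en-1-yl]cyclobut-2-en-1-one | O=C1C=C(OC)C1(C)/C(O[Si](C(C)C)(C(C)C)C(C)C)=C/Cc2c(OCc3ccccc3)c(Cc3c(OCc4ccccc4)c(C(=O)CCC)c(OCc4ccccc4)c(C)c3OC)c(OCc3ccccc3)c(C(C)=O)c2OCc2ccccc2 | intermediate (not isolated)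
26 | (3E,5Z)-7-Ar-3-methoxy-4-methyl-5-(triisopropylsilyloxy)hepta-1,3,5-trien-1-one | O=C=C/C(OC)=C(C)\C(O[Si](C(C)C)(C(C)C)C(C)C)=C\Cc2c(OCc3ccccc3)c(Cc3c(OCc4ccccc4)c(C(=O)CCC)c(OCc4ccccc4)c(C)c3OC)c(OCc3ccccc3)c(C(C)=O)c2OCc2ccccc2 | intermediate (not isolated)
27 | rac-6-(ArCH2)-3-methoxy-4-methyl-5-(triisopropylsilyloxy)cyclohexa-2,4-dien-1-one | O=C1C=C(OC)C(C)=C(O[Si](C(C)C)(C(C)C)C(C)C)C1Cc2c(OCc3ccccc3)c(Cc3c(OCc4ccccc4)c(C(=O)CCC)c(OCc4ccccc4)c(C)c3OC)c(OCc3ccccc3)c(C(C)=O)c2OCc2ccccc2 | intermediate (not isolated)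
28 | 2-(ArCH2)-5-methoxy-4-methyl-3-(triisopropylsilyloxy)phenol | COc1cc(O)c(Cc2c(OCc3ccccc3)c(Cc3c(OCc4ccccc4)c(C(=O)CCC)c(OCc4ccccc4)c(C)c3OC)c(OCc3ccccc3)c(C(C)=O)c2OCc2ccccc2)c(O[Si](C(C)C)(C(C)C)C(C)C)c1C | intermediate (not isolated)
29 | 2-(ArCH2)-5-methoxy-4-methylbenzene-1,3-diol | COc1cc(O)c(Cc2c(OCc3ccccc3)c(Cc3c(OCc4ccccc4)c(C(=O)CCC)c(OCc4ccccc4)c(C)c3OC)c(OCc3ccccc3)c(C(C)=O)c2OCc2ccccc2)c(O)c1C | intermediate
30 | 1-[3-(ArCH2)-2,4-dihydroxy-6-methoxy-5-methylphenyl]butan-1-one | CCCC(=O)c1c(OC)c(C)c(O)c(Cc2c(OCc3ccccc3)c(Cc3c(OCc4ccccc4)c(C(=O)CCC)c(OCc4ccccc4)c(C)c3OC)c(OCc3ccccc3)c(C(C)=O)c2OCc2ccccc2)c1O | intermediate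
31 | CNP0184345.0, 1-[3-({3-acetyl-5-[(3-butanoyl-2,6-dihydroxy-4-methoxy-5-methylphenyl)methyl]-2,4,6-trihydroxyphenyl}methyl)-2,6-dihydroxy-4-methoxy-5-methylphenyl]butan-1-one | CCCC(=O)c1c(O)c(C)c(OC)c(Cc2c(O)c(Cc3c(O)c(C)c(OC)c(C(=O)CCC)c3O)c(O)c(C(C)=O)c2O)c1O | target

**Step count and risks**

Total steps: 14. Longest linear sequence: 11 steps (1, 2, 3, 5, 6, 7, 8, 10, 12, 13, 14).

Steps most likely to fail:

1. Step 12. The crowded, fully substituted vinylketene may re-close, or acylate product phenol, faster than it captures the volatile ynol ether, so that conversion stalls and esters build up. The fallback exchanges the roles of the partners; it sets out from acid chloride 14 and comes back at diol 29, and so also avoids step 10. The ketene 19 is generated as before but trapped with commercial ethoxyethyne (Et3N, CH2Cl2, rt) to give the robust vinylogous ester rac-3-ethoxy-4-(ArCH2)cyclobut-2-en-1-one F1. Dilute HCl in THF hydrolyses this to the cyclobutane-1,3-dione, which should rest as the more substituted enol 3-hydroxy-2-(ArCH2)cyclobut-2-en-1-one F2. Silylation (i-Pr3SiOTf, Et3N) gives 2-(ArCH2)-3-(triisopropylsilyloxy)cyclobut-2-en-1-one F3, in which the bridging substituent sits on the future ketene α-carbon. Heating F3 with the more nucleophilic siloxypropyne 18 (toluene, 80–110 °C, the siloxyalkyne form of the same benzannulation) should close ring C with C2 as the only free hydroxyl, giving 4-(ArCH2)-2-methyl-3,5-bis(triisopropylsilyloxy)phenol F4. Methylation (MeI, K2CO3, acetone) gives the methyl ether F5, and Bu4NF/AcOH removes both silyl groups to give 29.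

2. Step 13. Boron trifluoride may strip benzyl groups from the ortho-benzyloxy ketones, with the benzyl cations re-adding at C1 of ring C, or the acid may cleave the diarylmethane bond of the electron-rich ring. The fallback replaces the acylium electrophile by a nitrile; it sets out from diol 29 and comes back at ketone 30. Hoesch reaction of 29 with butanenitrile (ZnCl2, HCl gas, Et2O, 0 °C) should give the ketiminium chloride of 30, F6, without O-acylation, and warm water hydrolyses it to 30.

3. Step 4. The acetyl-deactivated ring may add to acrylic acid too slowly, so that the acid polymerises or C-acylation to a chroman-4-one competes. The fallback puts the acetyl group in after the side chain; it sets out from acrylic acid 6 and comes back at acid 9. Purchased benzene-1,3,5-triol F7, which is far more nucleophilic, is heated with 6 (Amberlyst 15, toluene, 110 °C) to give 5,7-dihydroxychroman-2-one F8. C-Acetylation (Ac2O, BF3·OEt2) gives lactones 7 and 8, and aqueous NaOH opens either one to 9, in which the position of the acetyl group no longer matters.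

**Further compounds**

F1 | step 12 | rac-3-ethoxy-4-(ArCH2)cyclobut-2-en-1-one | CCOC1=CC(=O)C1Cc2c(OCc3ccccc3)c(Cc3c(OCc4ccccc4)c(C(=O)CCC)c(OCc4ccccc4)c(C)c3OC)c(OCc3ccccc3)c(C(C)=O)c2OCc2ccccc2
F2 | step 12 | 3-hydroxy-2-(ArCH2)cyclobut-2-en-1-one | O=C1CC(O)=C1Cc2c(OCc3ccccc3)c(Cc3c(OCc4ccccc4)c(C(=O)CCC)c(OCc4ccccc4)c(C)c3OC)c(OCc3ccccc3)c(C(C)=O)c2OCc2ccccc2
F3 | step 12 | 2-(ArCH2)-3-(triisopropylsilyloxy)cyclobut-2-en-1-one | O=C1CC(O[Si](C(C)C)(C(C)C)C(C)C)=C1Cc2c(OCc3ccccc3)c(Cc3c(OCc4ccccc4)c(C(=O)CCC)c(OCc4ccccc4)c(C)c3OC)c(OCc3ccccc3)c(C(C)=O)c2OCc2ccccc2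
F4 | step 12 | 4-(ArCH2)-2-methyl-3,5-bis(triisopropylsilyloxy)phenol | Oc1cc(O[Si](C(C)C)(C(C)C)C(C)C)c(Cc2c(OCc3ccccc3)c(Cc3c(OCc4ccccc4)c(C(=O)CCC)c(OCc4ccccc4)c(C)c3OC)c(OCc3ccccc3)c(C(C)=O)c2OCc2ccccc2)c(O[Si](C(C)C)(C(C)C)C(C)C)c1C
F5 | step 12 | methyl ether of F4, 2-(ArCH2)-5-methoxy-4-methyl-1,3-bis(triisopropylsilyloxy)benzene | COc1cc(O[Si](C(C)C)(C(C)C)C(C)C)c(Cc2c(OCc3ccccc3)c(Cc3c(OCc4ccccc4)c(C(=O)CCC)c(OCc4ccccc4)c(C)c3OC)c(OCc3ccccc3)c(C(C)=O)c2OCc2ccccc2)c(O[Si](C(C)C)(C(C)C)C(C)C)c1C
F6 | step 13 | ketiminium chloride of 30 | CCCC(=[NH2+])c1c(OC)c(C)c(O)c(Cc2c(OCc3ccccc3)c(Cc3c(OCc4ccccc4)c(C(=O)CCC)c(OCc4ccccc4)c(C)c3OC)c(OCc3ccccc3)c(C(C)=O)c2OCc2ccccc2)c1O.[Cl-]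
F7 | step 4 | benzene-1,3,5-triol (purchased) | Oc1cc(O)cc(O)c1
F8 | step 4 | 5,7-dihydroxychroman-2-one | O=C1CCc2c(O)cc(O)cc2O1
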